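The isocoumarin is opened at C8a–C1 and C4a–C4. Ring A carries the two carbon arms of the pyranone on the adjacent atoms C8a and C4a, right beside the C8 aryloxy group, so both arms are attached at once by inserting the C8a≡C4a aryne into a C–C bond of dimethyl malonate; the C8 oxygen sends the carbanion to C4a and the ester carbonyl to C8a. The aryne precursor is the fully O-methylated diaryl ether whose ring A bears triflate on C8a and trimethylsilyl on C4a, built by SNAr, Dakin oxidation and a bromine-guided silyl shift. Saponification, fusion with hexanoyl chloride and demethylation then give the target.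

Key step: step 7

Remark: isocoumarin numbering is used for ring A (C4a, C5–C8, C8a) and ring B is the pentylresorcinol ring; compounds 1, 6, 17 and 23 are taken as commercial, and all compounds are achiral apart from the transient racemic adduct 20.

Step 1
Reactants: 1 1,3-dimethoxy-5-pentylbenzene (olivetol dimethyl ether)
Product: 3 2,4-dimethoxy-6-pentylbenzaldehyde, via aryl iminium salt 2 (not isolated)
Conditions: POCl3, DMF, 0 to 60 °C; then aq NaOH
Reagents that add atoms: N,N-dimethylformamide, CN(C)C=O (formyl carbon); water, O (carbonyl oxygen)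
Why: Vilsmeier–Haack formylation, in which the chloroiminium electrophile should attack the ring carbon para to one methoxy group and ortho to the other (next to the pentyl chain) in preference to the more hindered carbon between the two methoxy groups, the iminium salt 2 being hydrolysed on work-up.

Step 2
Reactants: 3 2,4-dimethoxy-6-pentylbenzaldehyde
Product: 5 2,4-dimethoxy-6-pentylphenol, via aryl formate 4 (not isolated)
Conditions: mCPBA, CH2Cl2, 0 °C to rt; aq NaHCO3 wash; then K2CO3 (cat.), MeOH, rt, under N2
Reagents that add atoms: mCPBA, OOC(=O)c1cccc(Cl)c1 (one oxygen)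
Why: Dakin-type Baeyer–Villiger oxidation, in which the electron-rich aryl group migrates to oxygen in the Criegee adduct to give formate 4, which is methanolysed to the phenol.

Step 3
Reactants: 6 1-bromo-3-fluoro-5-methoxybenzene
Product: 9 2-bromo-6-fluoro-4-methoxybenzaldehyde, via aryllithium 7 (not isolated), via lithium aminoalkoxide 8 (not isolated)
Conditions: LiN(iPr)2, THF, −78 °C; DMF, −78 °C; then aq HCl
Reagents that add atoms: N,N-dimethylformamide, CN(C)C=O (formyl carbon and oxygen)
Why: Directed ortho-lithiation and formylation, in which the C–H flanked by fluorine and bromine is the most acidic site and is removed by the lithium amide at −78 °C without bromine–lithium exchange or loss of lithium halide, the aryllithium then adding to DMF.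

Step 4
Reactants: 5 2,4-dimethoxy-6-pentylphenol; 9 2-bromo-6-fluoro-4-methoxybenzaldehyde
Product: 10 2-bromo-6-(2,4-dimethoxy-6-pentylphenoxy)-4-methoxybenzaldehyde
Conditions: K2CO3, DMF, 100 °C, under N2
Reagents that add atoms: none
Why: Nucleophilic aromatic substitution by addition–elimination, in which the fluoride ortho to the formyl group is displaced by the phenoxide through a Meisenheimer adduct while the aryl bromide stays inert in the absence of a transition metal.

Step 5
Reactants: 10 2-bromo-6-(2,4-dimethoxy-6-pentylphenoxy)-4-methoxybenzaldehyde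
Product: 12 2-bromo-6-(2,4-dimethoxy-6-pentylphenoxy)-4-methoxyphenol, via aryl formate 11 (not isolated)
Conditions: mCPBA, CH2Cl2, 0 °C to rt; aq NaHCO3 wash; then K2CO3 (cat.), MeOH, rt
Reagents that add atoms: mCPBA, OOC(=O)c1cccc(Cl)c1 (one oxygen)
Why: Dakin-type Baeyer–Villiger oxidation, in which the aryl group carrying a para methoxy and an ortho aryloxy donor migrates in preference to hydrogen and the formate 11 is cleaved by methanolysis.

Step 6
Reactants: 12 2-bromo-6-(2,4-dimethoxy-6-pentylphenoxy)-4-methoxyphenol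
Product: 16 2-(2,4-dimethoxy-6-pentylphenoxy)-4-methoxy-6-(trimethylsilyl)phenyl trifluoromethanesulfonate, via silyl ether 13 (not isolated), via aryllithium 14 (not isolated), via lithium phenoxide 15 (not isolated)
Conditions: HMDS, THF, 70 °C; evaporate; n-BuLi, THF, −78 °C; Tf2O, −78 °C to rt
Reagents that add atoms: hexamethyldisilazane, C[Si](C)(C)N[Si](C)(C)C (trimethylsilyl group); trifluoromethanesulfonic anhydride, O=S(=O)(OS(=O)(=O)C(F)(F)F)C(F)(F)F (triflyl group)
Why: O-silylation followed by bromine–lithium exchange, which is far faster than deprotonation of any aryl C–H, triggers a 1,3 O-to-C silyl shift (retro-Brook rearrangement) that puts silicon exactly where bromine was, and the phenoxide is trapped as the triflate, the standard way from 2-bromophenols to 2-silylaryl triflates.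

Step 7
Reactants: 16 2-(2,4-dimethoxy-6-pentylphenoxy)-4-methoxy-6-(trimethylsilyl)phenyl trifluoromethanesulfonate; 17 dimethyl malonate
Product: 21 methyl 2-(2,4-dimethoxy-6-pentylphenoxy)-4-methoxy-6-(2-methoxy-2-oxoethyl)benzoate, via aryne 18 (not isolated), via aryl anion 19 (not isolated), via benzocyclobutenoxide 20 (not isolated)
Conditions: KF, 18-crown-6, 17 (2 equiv), THF, 0 °C to rt
Reagents that add atoms: none
Why: Fluoride removes silicon from C4a and the carbanion expels triflate from C8a to give aryne 18; potassium dimethyl malonate adds to C4a to give aryl anion 19, whose C8a carbanion attacks one ester carbonyl to form benzocyclobutenoxide 20, and cleavage of the strained bond between the two former malonate carbons leaves CO2Me on C8a and an ester-stabilised benzylic anion on C4a that is protonated to 21. The closest known reaction type is the acyl-alkylation of arynes from 2-silylaryl triflates by insertion into the C–C bond of malonates and beta-keto esters. No ring remains in the product, since the only ring formed is the transient four-membered ring of 20, closed in a 4-exo-trig manner and reopened by retro-aldol-type fragmentation. No stereocenter is created. The step needs regioselective addition to the unsymmetrical aryne, which the inductively withdrawing C8 aryloxy oxygen should secure by polarising the aryne so that the nucleophile enters at the distal C4a and the negative charge develops at C8a next to the C–O bond, while the excess of malonate limits arylation of the product by a second aryne.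

Step 8
Reactants: 21 methyl 2-(2,4-dimethoxy-6-pentylphenoxy)-4-methoxy-6-(2-methoxy-2-oxoethyl)benzoate
Product: 22 2-(carboxymethyl)-6-(2,4-dimethoxy-6-pentylphenoxy)-4-methoxybenzoic acid
Conditions: KOH, EtOH/H2O, reflux; then aq HCl
Reagents that add atoms: potassium hydroxide, [K+].[OH-] (one oxygen in each carboxyl group)
Why: Saponification of both methyl esters by acyl–oxygen cleavage, for which the hindered benzoate needs excess hydroxide at reflux while the diaryl ether and the aryl methyl ethers are inert to base.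

Step 9
Reactants: 22 2-(carboxymethyl)-6-(2,4-dimethoxy-6-pentylphenoxy)-4-methoxybenzoic acid; 23 hexanoyl chloride
Product: 27 8-(2,4-dimethoxy-6-pentylphenoxy)-6-methoxy-3-pentyl-1H-isochromen-1-one, via anhydride 24 (not isolated), via acyl anhydride 25 (not isolated), via isocoumarin acid 26 (not isolated)
Conditions: neat 23 (excess), 200 °C
Reagents that add atoms: none
Why: Thermal condensation of a homophthalic acid with an acyl chloride, in which the acid chloride dehydrates 22 to anhydride 24 and C-acylates its enol at C4 to 25, the enol oxygen of the new ketone opens the anhydride at the aryl carbonyl to give the isocoumarin-4-carboxylic acid 26, and this loses CO2 at 200 °C, the classical fusion route to 3-alkylisocoumarins.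

Step 10
Reactants: 27 8-(2,4-dimethoxy-6-pentylphenoxy)-6-methoxy-3-pentyl-1H-isochromen-1-one
Product: 28 8-(2,4-dihydroxy-6-pentylphenoxy)-6-hydroxy-3-pentyl-1H-isochromen-1-one
Conditions: BBr3 (excess), CH2Cl2, −78 °C to rt; then H2O
Reagents that add atoms: none
Why: Lewis-acid cleavage of the three aryl methyl ethers, in which BBr3 coordinates each methoxy oxygen and bromide removes the methyl group by SN2 attack, while the diaryl ether (no sp3 carbon on oxygen) and the lactone should survive and hydrolysis of the aryl borates frees the triphenol.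

Compound list
1 | 1,3-dimethoxy-5-pentylbenzene (olivetol dimethyl ether) | CCCCCc1cc(OC)cc(OC)c1 | starting material
2 | [(2,4-dimethoxy-6-pentylphenyl)methylidene]dimethyliminium chloride (not isolated) | CCCCCc1cc(OC)cc(OC)c1C=[N+](C)C.[Cl-] | intermediate
3 | 2,4-dimethoxy-6-pentylbenzaldehyde | CCCCCc1cc(OC)cc(OC)c1C=O | intermediate
4 | 2,4-dimethoxy-6-pentylphenyl formate (not isolated) | CCCCCc1cc(OC)cc(OC)c1OC=O | intermediate
5 | 2,4-dimethoxy-6-pentylphenol | CCCCCc1cc(OC)cc(OC)c1O | intermediate
6 | 1-bromo-3-fluoro-5-methoxybenzene | COc1cc(F)cc(Br)c1 | starting material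
7 | (2-bromo-6-fluoro-4-methoxyphenyl)lithium (not isolated) | COc1cc(F)c([Li])c(Br)c1 | intermediate
8 | lithium (2-bromo-6-fluoro-4-methoxyphenyl)(dimethylamino)methanolate (not isolated) | [Li+].[O-]C(N(C)C)c1c(F)cc(OC)cc1Br | intermediate
9 | 2-bromo-6-fluoro-4-methoxybenzaldehyde | COc1cc(F)c(C=O)c(Br)c1 | intermediate
10 | 2-bromo-6-(2,4-dimethoxy-6-pentylphenoxy)-4-methoxybenzaldehyde | CCCCCc1cc(OC)cc(OC)c1Oc1cc(OC)cc(Br)c1C=O | intermediate
11 | 2-bromo-6-(2,4-dimethoxy-6-pentylphenoxy)-4-methoxyphenyl formate (not isolated) | CCCCCc1cc(OC)cc(OC)c1Oc1cc(OC)cc(Br)c1OC=O | intermediate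
12 | 2-bromo-6-(2,4-dimethoxy-6-pentylphenoxy)-4-methoxyphenol | CCCCCc1cc(OC)cc(OC)c1Oc1cc(OC)cc(Br)c1O | intermediate
13 | [2-bromo-6-(2,4-dimethoxy-6-pentylphenoxy)-4-methoxyphenoxy]trimethylsilane (not isolated) | CCCCCc1cc(OC)cc(OC)c1Oc1cc(OC)cc(Br)c1O[Si](C)(C)C | intermediate
14 | [3-(2,4-dimethoxy-6-pentylphenoxy)-5-methoxy-2-(trimethylsilyloxy)phenyl]lithium (not isolated) | CCCCCc1cc(OC)cc(OC)c1Oc1cc(OC)cc([Li])c1O[Si](C)(C)C | intermediate
15 | lithium 2-(2,4-dimethoxy-6-pentylphenoxy)-4-methoxy-6-(trimethylsilyl)phenolate (not isolated) | CCCCCc1cc(OC)cc(OC)c1Oc1cc(OC)cc([Si](C)(C)C)c1[O-].[Li+] | intermediate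
16 | 2-(2,4-dimethoxy-6-pentylphenoxy)-4-methoxy-6-(trimethylsilyl)phenyl trifluoromethanesulfonate | CCCCCc1cc(OC)cc(OC)c1Oc1cc(OC)cc([Si](C)(C)C)c1OS(=O)(=O)C(F)(F)F | intermediate
17 | dimethyl malonate | COC(=O)CC(=O)OC | starting material
18 | 3-(2,4-dimethoxy-6-pentylphenoxy)-5-methoxybenzyne, the C8a≡C4a aryne (not isolated) | CCCCCc1cc(OC)cc(OC)c1OC1=CC(OC)=CC#C1 | intermediate
19 | potassium salt of the C8a aryl anion of dimethyl 2-[3-(2,4-dimethoxy-6-pentylphenoxy)-5-methoxyphenyl]malonate (not isolated) | COC(=O)C(C(=O)OC)c1cc(OC)cc(Oc2c(OC)cc(OC)cc2CCCCC)[c-]1.[K+] | intermediate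
20 | potassium 2-(2,4-dimethoxy-6-pentylphenoxy)-4,8-dimethoxy-7-(methoxycarbonyl)bicyclo[4.2.0]octa-1,3,5-trien-8-olate (transient mixture of stereoisomers, not isolated) | COC(=O)C1c2cc(OC)cc(Oc3c(OC)cc(OC)cc3CCCCC)c2C1([O-])OC.[K+] | intermediate
21 | methyl 2-(2,4-dimethoxy-6-pentylphenoxy)-4-methoxy-6-(2-methoxy-2-oxoethyl)benzoate | COC(=O)Cc1cc(OC)cc(Oc2c(OC)cc(OC)cc2CCCCC)c1C(=O)OC | intermediate
22 | 2-(carboxymethyl)-6-(2,4-dimethoxy-6-pentylphenoxy)-4-methoxybenzoic acid | CCCCCc1cc(OC)cc(OC)c1Oc1cc(OC)cc(CC(=O)O)c1C(=O)O | intermediate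
23 | hexanoyl chloride | CCCCCC(=O)Cl | starting material
24 | 8-(2,4-dimethoxy-6-pentylphenoxy)-6-methoxyisochromane-1,3-dione (not isolated) | CCCCCc1cc(OC)cc(OC)c1Oc1cc(OC)cc2c1C(=O)OC(=O)C2 | intermediate
25 | 8-(2,4-dimethoxy-6-pentylphenoxy)-4-hexanoyl-6-methoxyisochromane-1,3-dione (not isolated) | CCCCCc1cc(OC)cc(OC)c1Oc1cc(OC)cc2c1C(=O)OC(=O)C2C(=O)CCCCC | intermediate
26 | 8-(2,4-dimethoxy-6-pentylphenoxy)-6-methoxy-1-oxo-3-pentyl-1H-isochromene-4-carboxylic acid (not isolated) | CCCCCc1cc(OC)cc(OC)c1Oc1cc(OC)cc2c1C(=O)OC(CCCCC)=C2C(=O)O | intermediate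
27 | 8-(2,4-dimethoxy-6-pentylphenoxy)-6-methoxy-3-pentyl-1H-isochromen-1-one | CCCCCc1cc2cc(OC)cc(Oc3c(OC)cc(OC)cc3CCCCC)c2c(=O)o1 | intermediate
28 | 8-(2,4-dihydroxy-6-pentylphenoxy)-6-hydroxy-3-pentyl-1H-isochromen-1-one | CCCCCc1cc2cc(O)cc(Oc3c(O)cc(O)cc3CCCCC)c2c(=O)o1 | target

Total step count: 10 steps.
Longest linear sequence: 9 steps (steps 1, 2, 4, 5, 6, 7, 8, 9 and 10, from olivetol dimethyl ether 1); step 3 makes the ring A partner in a side branch.

Steps most likely to fail

Step 7 (aryne insertion). The aryl anion may be protonated before it closes onto the ester, which would leave a plain arylmalonate. The malonate may add at the wrong aryne carbon. The product may be arylated by a second aryne. The fallback makes the homophthalic acid without an aryne; it sets out from bromo aldehyde 10 and comes back at diacid 22. Chlorite oxidation of 10 (NaClO2, NaH2PO4, 2-methyl-2-butene, t-BuOH/H2O) should give 2-bromo-6-(2,4-dimethoxy-6-pentylphenoxy)-4-methoxybenzoic acid F1. A copper-catalysed Hurtley coupling of its sodium salt with dimethyl malonate 17 (NaH, CuBr, neat 17, 80 °C), which is assisted by the ortho carboxylate, should give dimethyl 2-[2-carboxy-3-(2,4-dimethoxy-6-pentylphenoxy)-5-methoxyphenyl]malonate F2. Hydrolysis (KOH, EtOH/H2O, reflux) should give 2-[2-carboxy-3-(2,4-dimethoxy-6-pentylphenoxy)-5-methoxyphenyl]malonic acid F3, which should lose CO2 on acidification and warming to give 22.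

Step 9 (fusion at 200 °C). Hot acid chloride and HCl may acylate or degrade the electron-rich ring B, and the decarboxylation may stay incomplete. The fallback makes the same bonds stepwise under mild conditions; it sets out from diacid 22 and comes back at 27. Ac2O in toluene at reflux should close 22 to the anhydride 24, which is isolated here. C-acylation at C4 with hexanoyl chloride 23 (1,1,3,3-tetramethylguanidine, Et3N, MeCN, 0 °C) should give 25. Hydrolysis and decarboxylation (aq HCl, dioxane, 80 °C) should give 2-(2,4-dimethoxy-6-pentylphenoxy)-4-methoxy-6-(2-oxoheptyl)benzoic acid F4. Cyclodehydration (p-TsOH, toluene, reflux with removal of water) should then give 27.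

Step 6 (silyl shift and triflation in one flask). The aryllithium may be quenched before silicon migrates, the migration may stay incomplete, or the crowded lithium phenoxide may be triflated poorly. The fallback brings silicon in from outside and forms the triflate under amine conditions; it sets out from bromophenol 12 and comes back at 16. Isopropyl isocyanate (Et3N cat., CH2Cl2) should give 2-bromo-6-(2,4-dimethoxy-6-pentylphenoxy)-4-methoxyphenyl N-isopropylcarbamate F5. Temporary N-silylation (TBSOTf, TMEDA, Et2O) should give the N-(tert-butyldimethylsilyl) carbamate F6. Bromine–lithium exchange (n-BuLi, −78 °C) and a TMSCl quench should give the C-silylated N-silyl carbamate F7. Acidic work-up should remove the N-silyl group to give 2-(2,4-dimethoxy-6-pentylphenoxy)-4-methoxy-6-(trimethylsilyl)phenyl N-isopropylcarbamate F8. Et2NH and DBU in MeCN at 40 °C should free 2-(2,4-dimethoxy-6-pentylphenoxy)-4-methoxy-6-(trimethylsilyl)phenol F9 as its amidinium phenoxide, and PhNTf2 in the same flask should give 16.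

Further compounds
F1 | step 7 | 2-bromo-6-(2,4-dimethoxy-6-pentylphenoxy)-4-methoxybenzoic acid | CCCCCc1cc(OC)cc(OC)c1Oc1cc(OC)cc(Br)c1C(=O)O
F2 | step 7 | dimethyl 2-[2-carboxy-3-(2,4-dimethoxy-6-pentylphenoxy)-5-methoxyphenyl]malonate | CCCCCc1cc(OC)cc(OC)c1Oc1cc(OC)cc(C(C(=O)OC)C(=O)OC)c1C(=O)O
F3 | step 7 | 2-[2-carboxy-3-(2,4-dimethoxy-6-pentylphenoxy)-5-methoxyphenyl]malonic acid | CCCCCc1cc(OC)cc(OC)c1Oc1cc(OC)cc(C(C(=O)O)C(=O)O)c1C(=O)O
F4 | step 9 | 2-(2,4-dimethoxy-6-pentylphenoxy)-4-methoxy-6-(2-oxoheptyl)benzoic acid | CCCCCC(=O)Cc1cc(OC)cc(Oc2c(OC)cc(OC)cc2CCCCC)c1C(=O)O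
F5 | step 6 | 2-bromo-6-(2,4-dimethoxy-6-pentylphenoxy)-4-methoxyphenyl N-isopropylcarbamate | CCCCCc1cc(OC)cc(OC)c1Oc1cc(OC)cc(Br)c1OC(=O)NC(C)C
F6 | step 6 | 2-bromo-6-(2,4-dimethoxy-6-pentylphenoxy)-4-methoxyphenyl N-(tert-butyldimethylsilyl)-N-isopropylcarbamate | CCCCCc1cc(OC)cc(OC)c1Oc1cc(OC)cc(Br)c1OC(=O)N(C(C)C)[Si](C)(C)C(C)(C)C
F7 | step 6 | 2-(2,4-dimethoxy-6-pentylphenoxy)-4-methoxy-6-(trimethylsilyl)phenyl N-(tert-butyldimethylsilyl)-N-isopropylcarbamate | CCCCCc1cc(OC)cc(OC)c1Oc1cc(OC)cc([Si](C)(C)C)c1OC(=O)N(C(C)C)[Si](C)(C)C(C)(C)C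
F8 | step 6 | 2-(2,4-dimethoxy-6-pentylphenoxy)-4-methoxy-6-(trimethylsilyl)phenyl N-isopropylcarbamate | CCCCCc1cc(OC)cc(OC)c1Oc1cc(OC)cc([Si](C)(C)C)c1OC(=O)NC(C)C
F9 | step 6 | 2-(2,4-dimethoxy-6-pentylphenoxy)-4-methoxy-6-(trimethylsilyl)phenol | CCCCCc1cc(OC)cc(OC)c1Oc1cc(OC)cc([Si](C)(C)C)c1O
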